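The leftover is this flask's ledger. It holds 0.26 M of substrate against 0.156 M of first nucleophile and 0.390 M of second nucleophile, so the nucleophiles together exceed the substrate, and what remains of each shows how the substrate was shared.

| flask | substrate | first nucleophile | second nucleophile | remark | time |
|---|---|---|---|---|---|
| zeta | 0.17 M | 0.156 M | 0.39 M | run made earlier |  |
| beta | 0.39 M | 0.156 M | 0.39 M | run made earlier |  |
| theta | 0.26 M | 0.156 M | 0.78 M | run made earlier |  |
| flask | 0.26 M | 0.156 M | 0.390 M |  | 15 d |

| run | time / d | other capture product / % | target / % |
|---|---|---|---|
| zeta | 0.625 | 51 | 41 |
| zeta | 1.25 | 52 | 34 |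
| zeta | 2.08 | 52 | 33 |
| zeta | 3.00 | 54 | 22 |
| zeta | 5.00 | 52 | 18 |
| zeta | 10.0 | 53 | 17 |
| beta | 0.625 | 59 | 32 |
| beta | 1.25 | 60 | 26 |
| beta | 2.08 | 62 | 26 |
| beta | 3.00 | 62 | 23 |
| beta | 5.00 | 61 | 12 |
| beta | 10.0 | 62 | 9 |
| theta | 0.833 | 65 | 26 |
| theta | 2.50 | 70 | 15 |
| theta | 4.00 | 69 | 9 |
| theta | 6.00 | 71 | 10 |
| theta | 10.0 | 73 | 9 |

(each reading ± 2 percentage points)

* share of other capture product in other capture product plus target at 8.0 min
* share of other capture product in other capture product plus target at 8.0 h
* share of other capture product in other capture product plus target at 15 d
* which of other capture product and target there is more of at 15 d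



In the earlier runs other capture product changes little after the first readings while target falls, so we take the split as made early and the fading as coming later. If each nucleophile is used at a rate proportional to its own concentration, dividing one rate by the other removes time: the logarithm of charge over remainder for first nucleophile, over the same logarithm for second nucleophile, stays constant. We count first nucleophile used as substrate charged minus other capture product. Zeta's mean plateau of 52.6 % then gives 2.79, and theta's 70.8 % gives 2.49. Beta used nearly all of its first nucleophile, leaving too little to read. The mean, 2.64, is our selectivity factor, read from readings with their scatter.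

So in this flask other capture product over target starts at [second nucleophile]/[first nucleophile] divided by the factor, a share of 48.7 %. We expect about that at 8.0 min if capture has barely begun, and a rising share after it. By 15 d other capture product should lead, as in theta's last reading, 73 % against 9 %.

The forecast says 51 %, a little above our start share, then 57 % and 82 %, with other capture product ahead, on the grounds of “fast competitive capture, then slow target loss”.

The flask gives 49.7 %, 58.7 % and 84.9 %, with other capture product ahead, 57.3 % against 10.2 %, and a net 29.8 % of the substrate charged has passed from target into isomer of the product. The other capture product's 57.3 % took 38.2 % of the second nucleophile's charge, and raising the fraction this leaves to the power 2.64 gives 28.1 % of first nucleophile remaining; the flask holds 28.9 %.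

    substrate ⇌ intermediate (K = 0.170, k = 1.70 × 10⁻⁴ /s)
    second nucleophile + target → over-reaction product (k = 5.30 × 10⁻⁷ /M/s)
    second nucleophile + intermediate → other capture product (k = 0.0190 /M/s)
    substrate ⇌ dormant form (K = 0.860, k = 3.70 × 10⁻⁶ /s)
    first nucleophile + intermediate → target (k = 0.0490 /M/s)
    target ⇌ isomer of the product (K = 2.90, k = 2.90 × 10⁻⁶ /s)

For the neighbour charged with 0.62 M of first nucleophile, the factor gives a start share of 19.2 %. Computed, that neighbour stands at 19.7 % at 8.0 min, the earliest time asked.

All runs were generated by integration for an exercise, noise included.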